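**Plan** (cembrane numbering: C1–C14 = carbocycle, C15 = CMe2, C18 = CH2O, C19 = CHO; the tetrahydrofuran is O–C3–C2–C1–C15)
1. Cuts: first the malonyl–O18 ester. Then, inside the five-membered ring, the O–C15 bond is traded for a C2–C15 bond and C3 is raised to C=O. This turns the bridged oxabicyclo[11.2.1] core into a fused bicyclo[12.1.0] (casbane-type) cyclopropyl ketone. Last come C12–C13 (B-alkyl Suzuki), C3–C4 (aldol) and C7=C8 (HWE).
2. Enabling feature: ring carbons C2–C1–C15 are contiguous, C15 is a gem-dimethyl carbon bound to the ring O, and C3 is the other O-bearing ring carbon. C2/C1/C15 can therefore be stored as a 2,2-dimethylcyclopropane whose C2–C15 bond is pushed by tertiary C15 and pulled by a C3 ketone, and the ketone oxygen then takes C15.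
3. Forward order: the three-membered ring is bought in. The chain is joined by HWE and aldol, and the 14-membered ring is closed by Suzuki coupling. The three-membered ring then grows by two atoms (C3, O) to the five-membered ring and is reduced in the same flask, after which C19 and C18 are adjusted and O18 is malonylated.
4. Stereochemistry: C1 comes from (1R,3R)-chrysanthemic acid and is a spectator in the key step. C4 comes from an Evans syn-aldol reaction. C3 comes from hydride attack on the outer face of the bridgehead oxocarbenium ion.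
5. Alkenes: 11Z comes from an iodo-Wittig olefination plus stereoretentive coupling, and 7E from the HWE reaction.

Key step: step 16

Assumption: compounds 1, 6, 7, 10 and 13 are treated as commercial, and the cembrane numbering above is used for all chain and macrocyclic compounds.

**Step 1**
Reactants: 1 (1R,3R)-chrysanthemic acid
Product: 2 Weinreb amide (1R,3R)-N-methoxy-N,2,2-trimethyl-3-(2-methylprop-1-en-1-yl)cyclopropane-1-carboxamide
Conditions: MeNH(OMe)·HCl, EDC·HCl, Et3N, DMAP (cat.), CH2Cl2, 0 °C → rt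
Reagents that add atoms: N,O-dimethylhydroxylamine hydrochloride, CNOC.Cl
Why: Carbodiimide amide coupling to the Weinreb amide leaves both ring stereocentres and the alkene untouched and stores C3 at a level that can be stopped at the aldehyde in step 4.

**Step 2**
Reactants: 2 Weinreb amide
Product: 3 (1R,3R)-3-formyl-N-methoxy-N,2,2-trimethylcyclopropane-1-carboxamide
Conditions: O3, CH2Cl2, −78 °C; then Me2S, −78 °C → rt
Reagents that add atoms: ozone, [O-][O+]=O
Why: Ozonolysis with reductive work-up cleaves the only C=C bond to the C14 aldehyde (the standard chrysanthemate-to-caronaldehyde degradation), and the thermodynamically preferred trans-cyclopropane does not epimerise.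

**Step 3**
Reactants: 3 formyl Weinreb amide
Product: 4 (1R,3R)-3-ethenyl-N-methoxy-N,2,2-trimethylcyclopropane-1-carboxamide
Conditions: Ph3PCH3Br, KOtBu, THF, 0 °C
Reagents that add atoms: methyltriphenylphosphonium bromide, C[P+](c1ccccc1)(c1ccccc1)c1ccccc1.[Br-]
Why: Wittig methylenation of the aldehyde is much faster than attack on the Weinreb amide, and the trans-cyclopropanecarbaldehyde keeps the C1 configuration.

**Step 4**
Reactants: 4 vinyl Weinreb amide
Product: 5 (1R,3R)-3-ethenyl-2,2-dimethylcyclopropane-1-carbaldehyde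
Conditions: DIBAL-H (1.2 equiv), THF, −78 °C; aq. Rochelle salt
Reagents that add atoms: none
Why: DIBAL-H reduction of a Weinreb amide stops at the chelated hemiaminal, which releases the aldehyde only on work-up, and the vinyl group is inert.

**Step 5**
Reactants: 6 hex-5-enoyl chloride; 7 (4S)-4-benzyl-1,3-oxazolidin-2-one
Product: 8 (4S)-4-benzyl-3-(hex-5-enoyl)-1,3-oxazolidin-2-one
Conditions: Et3N, DMAP (cat.), CH2Cl2, 0 °C → rt
Reagents that add atoms: none
Why: DMAP-catalysed N-acylation of the oxazolidinone with an acid chloride installs the Evans auxiliary without touching its stereocentre.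

**Step 6**
Reactants: 8 hexenoyl imide
Product: 9 5-[(4S)-4-benzyl-2-oxo-1,3-oxazolidin-3-yl]-5-oxopentanal
Conditions: O3, CH2Cl2, −78 °C; then Me2S, −78 °C → rt
Reagents that add atoms: ozone, [O-][O+]=O
Why: Ozonolysis with reductive work-up of the single terminal alkene gives the C7 aldehyde, and the imide is inert to ozone and Me2S.

**Step 7**
Reactants: 10 3-[(tert-butyldimethylsilyl)oxy]propanal
Product: 11 tert-butyl{[(3Z)-4-iodopent-3-en-1-yl]oxy}dimethylsilane
Conditions: EtPPh3I, n-BuLi, THF, rt; I2, −78 °C; NaHMDS, −20 °C; then 10, −78 °C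
Reagents that add atoms: ethyltriphenylphosphonium iodide, CC[P+](c1ccccc1)(c1ccccc1)c1ccccc1.[I-]; iodine, II
Why: The Stork–Zhao-type Wittig olefination with the α-iodo ylide runs under kinetic control through the cis-oxaphosphetane and places iodine cis to the C10 chain, which is the geometry later handed on to C11=C12.

**Step 8**
Reactants: 11 (Z)-vinyl iodide silyl ether
Product: 12 (2Z)-5-bromo-2-iodopent-2-ene
Conditions: Ph3PBr2, CH2Cl2, 0 °C → rt
Reagents that add atoms: dibromotriphenylphosphorane, BrP(Br)(c1ccccc1)(c1ccccc1)c1ccccc1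
Why: Direct Appel-type bromination of a primary silyl ether (oxyphosphonium ion, SN2) replaces OTBS by Br in one operation and does not affect the vinyl iodide.

**Step 9**
Reactants: 12 bromide; 13 triethyl phosphonoacetate
Product: 14 ethyl (5Z)-2-(diethoxyphosphoryl)-6-iodohept-5-enoate (racemic at C8)
Conditions: NaH, DMF, 0 °C; then 12, NaI (cat.), 50 °C
Reagents that add atoms: none
Why: SN2 C-alkylation of the soft, weakly basic phosphonoacetate anion with a primary bromide is standard and keeps E2 loss of HBr low, and the new C8 centre disappears in step 10.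

**Step 10**
Reactants: 14 phosphonate; 9 aldehyde imide
Product: 15 ethyl (2E)-7-[(4S)-4-benzyl-2-oxo-1,3-oxazolidin-3-yl]-2-[(3Z)-4-iodopent-3-en-1-yl]-7-oxohept-2-enoate
Conditions: LiCl, DBU, MeCN, 0 °C → rt
Reagents that add atoms: none
Why: The Horner–Wadsworth–Emmons olefination under Masamune–Roush conditions collapses through the less crowded adduct and puts CO2Et trans to C6 (7E); the mild base spares the imide, and any minor Z isomer should be removable by chromatography.

**Step 11**
Reactants: 15 enoate imide; 5 cyclopropanecarbaldehyde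
Product: 17 Evans syn-aldol adduct ethyl (2E,6S,7R)-6-{[(4S)-4-benzyl-2-oxo-1,3-oxazolidin-3-yl]carbonyl}-7-[(1R,3R)-3-ethenyl-2,2-dimethylcyclopropyl]-7-hydroxy-2-[(3Z)-4-iodopent-3-en-1-yl]hept-2-enoate, via dibutylboron Z-enolate 16 (not isolated)
Conditions: Bu2BOTf, Et3N, CH2Cl2, 0 °C; then 5, −78 → 0 °C; H2O2, MeOH, pH 7 buffer
Reagents that add atoms: none
Why: In the Evans syn-aldol reaction the boron Z-enolate reacts through a closed chair transition state whose face is dictated by the (S)-benzyl auxiliary, which sets C4 (the centre that survives) and C3 under reagent control that overrides the chiral aldehyde.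

**Step 12**
Reactants: 17 aldol adduct
Product: 18 ethyl (2E,6R,7R)-7-[(1R,3R)-3-ethenyl-2,2-dimethylcyclopropyl]-7-hydroxy-6-(hydroxymethyl)-2-[(3Z)-4-iodopent-3-en-1-yl]hept-2-enoate
Conditions: LiBH4, Et2O, H2O (1 equiv), 0 °C
Reagents that add atoms: none
Why: Reductive removal of the auxiliary with LiBH4 is faster at the activated imide carbonyl than at the conjugated ethyl ester at 0 °C and gives the C18 alcohol without epimerising C4.

**Step 13**
Reactants: 18 diol
Product: 19 ethyl (2E,6R,7R)-6-{[(tert-butyldiphenylsilyl)oxy]methyl}-7-[(1R,3R)-3-ethenyl-2,2-dimethylcyclopropyl]-7-hydroxy-2-[(3Z)-4-iodopent-3-en-1-yl]hept-2-enoate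
Conditions: TBDPSCl, imidazole, CH2Cl2, 0 °C
Reagents that add atoms: tert-butyl(chloro)diphenylsilane, CC(C)(C)[Si](Cl)(c1ccccc1)c1ccccc1
Why: Silylation with the bulky chloride is selective for the primary C18 hydroxyl over the hindered secondary cyclopropyl carbinol, and this acid-stable silyl ether is chosen to survive step 16.

**Step 14**
Reactants: 19 silyl ether
Product: 21 macrocyclic alcohol ethyl (1R,2R,3R,4R,7E,11Z)-18-[(tert-butyldiphenylsilyl)oxy]-3-hydroxy-2,15-cyclocembra-7,11-dien-19-oate (14-membered ring trans-fused to the cyclopropane C1–C2–C15), via B-alkyl-9-BBN borane 20 (not isolated)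
Conditions: 9-BBN-H (2.5 equiv), THF, rt; then slow addition to PdCl2(dppf) (20 mol %), AsPh3, Cs2CO3, DMF–THF–H2O, 1 mM, 50 °C
Reagents that add atoms: none
Why: Anti-Markovnikov hydroboration of the only monosubstituted alkene, followed by an intramolecular B-alkyl Suzuki–Miyaura coupling at high dilution, closes the 14-membered ring at C12–C13 with retention of the vinyl iodide geometry (11Z), and C3 is still an alcohol, so the base meets no epimerisable ketone.

**Step 15**
Reactants: 21 macrocyclic alcohol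
Product: 22 macrocyclic cyclopropyl ketone ethyl (1R,2R,4R,7E,11Z)-18-[(tert-butyldiphenylsilyl)oxy]-3-oxo-2,15-cyclocembra-7,11-dien-19-oate
Conditions: Dess–Martin periodinane, CH2Cl2, 0 °C → rt
Reagents that add atoms: none
Why: Dess–Martin oxidation of the cyclopropyl carbinol is close to neutral, so the α-centre C4 and the β-silyloxy group are safe, and it installs the acceptor that activates the cyclopropane.

**Step 16**
Reactants: 22 macrocyclic cyclopropyl ketone
Product: 25 ethyl (1R,3R,4R,7E,11Z)-18-[(tert-butyldiphenylsilyl)oxy]-3,15-epoxycembra-7,11-dien-19-oate, via bridged dihydrofuran 23 (not isolated), via bridgehead oxocarbenium trifluoroacetate 24 (not isolated)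
Conditions: TMSOTf (0.2 equiv), CH2Cl2, −40 → 0 °C; then Et3SiH (5 equiv), CF3CO2H (2 equiv), −78 → −40 °C
Reagents that add atoms: none
Why: TMSOTf silylates the C3 carbonyl oxygen of the preferred s-cis (bisected) conformer, the donor–acceptor C2–C15 bond then breaks heterolytically to a tertiary C15 cation and a C3=C2 silyl enol ether with O cis to C1, and the enol oxygen closes on C15 with loss of TMS+, so that the three-membered ring C2–C1–C15 takes up C3 and O and becomes the five-membered ring O–C3=C2–C1–C15 of 23. This is the acid-promoted Cloke–Wilson rearrangement of a cyclopropyl ketone (the ketone counterpart of the known isomerisation of chrysanthemic acid to its γ-lactone), followed in the same flask by ionic hydrogenation of the enol ether. The only ring closed is the five-membered one, by O-alkylation of an endocyclic enol (enol-endo) at a free tertiary cation; a concerted displacement would be 5-endo-tet and is geometrically excluded, which is why the gem-dimethyl donor at C15 is essential. The ring expansion itself creates no stereocentre (C15 is gem-dimethyl, C2 becomes sp2) and C1 is a spectator that keeps the configuration of 1; C3 is set when CF3CO2H protonates C2 and Et3SiH attacks the bridgehead oxocarbenium 24 from its outer face, anti to the C1–C14 bond, because the inner face is covered by the eleven-carbon bridge C4–C14, in line with the inside-attack model for 3-alkyl five-membered oxocarbenium ions, giving the cis-1,3-bridged (3R) ring. Regioselectivity (C2–C15 and not C2–C1 cleavage) follows from tertiary versus secondary cation stability; chemoselectivity over C11=C12 and the enoate follows from activation at oxygen in the first stage and from the far higher basicity of the enol ether in the second. Retention at C4 needs hydride capture to outrun tautomerisation to the exocyclic enol ether, which low temperature and excess silane should secure.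

**Step 17**
Reactants: 25 tetrahydrofuran ester
Product: 26 (1R,3R,4R,7E,11Z)-18-[(tert-butyldiphenylsilyl)oxy]-3,15-epoxycembra-7,11-dien-19-ol
Conditions: DIBAL-H (2.5 equiv), CH2Cl2, −78 °C; aq. Rochelle salt
Reagents that add atoms: none
Why: DIBAL-H 1,2-reduction of the α,β-unsaturated ester gives the allylic alcohol and leaves the cyclic ether, the silyl ether and both alkenes alone.

**Step 18**
Reactants: 26 silyl-protected allylic alcohol
Product: 27 (1R,3R,4R,7E,11Z)-3,15-epoxycembra-7,11-diene-18,19-diol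
Conditions: TBAF, THF, rt
Reagents that add atoms: none
Why: Fluoride-induced desilylation frees the C18 hydroxyl under conditions that touch no other group.

**Step 19**
Reactants: 27 diol
Product: 28 (1R,3R,4R,7E,11Z)-18-hydroxy-3,15-epoxycembra-7,11-dien-19-al
Conditions: activated MnO2, CH2Cl2, rt
Reagents that add atoms: none
Why: MnO2 oxidises only the allylic C19 alcohol and not the saturated primary C18 alcohol, and the (E)-enal formed is already the thermodynamic isomer.

**Step 20**
Reactants: 28 hydroxy enal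
Product: 29 target, 3-{[(1R,3R,4R,7E,11Z)-3,15-epoxy-19-oxocembra-7,11-dien-18-yl]oxy}-3-oxopropanoic acid
Conditions: Meldrum's acid (1.2 equiv), toluene, 85 °C
Reagents that add atoms: Meldrum's acid, CC1(C)OC(=O)CC(=O)O1
Why: Thermal alcoholysis of Meldrum's acid (acyl ring opening with loss of acetone) delivers the malonic half ester directly, without base or a protecting group on the acid.

**Compound list**
1 | (1R,3R)-2,2-dimethyl-3-(2-methylprop-1-en-1-yl)cyclopropane-1-carboxylic acid [(+)-trans-chrysanthemic acid] | CC(C)=C[C@@H]1[C@@H](C(=O)O)C1(C)C | starting material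
2 | (1R,3R)-N-methoxy-N,2,2-trimethyl-3-(2-methylprop-1-en-1-yl)cyclopropane-1-carboxamide | CC(C)=C[C@@H]1[C@@H](C(=O)N(C)OC)C1(C)C | intermediate
3 | (1R,3R)-3-formyl-N-methoxy-N,2,2-trimethylcyclopropane-1-carboxamide | O=C[C@@H]1[C@@H](C(=O)N(C)OC)C1(C)C | intermediate
4 | (1R,3R)-3-ethenyl-N-methoxy-N,2,2-trimethylcyclopropane-1-carboxamide | C=C[C@@H]1[C@@H](C(=O)N(C)OC)C1(C)C | intermediate
5 | (1R,3R)-3-ethenyl-2,2-dimethylcyclopropane-1-carbaldehyde | C=C[C@@H]1[C@@H](C=O)C1(C)C | intermediate
6 | hex-5-enoyl chloride | C=CCCCC(=O)Cl | starting material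
7 | (4S)-4-benzyl-1,3-oxazolidin-2-one | O=C1N[C@@H](Cc2ccccc2)CO1 | starting material
8 | (4S)-4-benzyl-3-(hex-5-enoyl)-1,3-oxazolidin-2-one | C=CCCCC(=O)N1[C@@H](Cc2ccccc2)COC1=O | intermediate
9 | 5-[(4S)-4-benzyl-2-oxo-1,3-oxazolidin-3-yl]-5-oxopentanal | O=CCCCC(=O)N1[C@@H](Cc2ccccc2)COC1=O | intermediate
10 | 3-[(tert-butyldimethylsilyl)oxy]propanal | O=CCCO[Si](C)(C)C(C)(C)C | starting material
11 | tert-butyl{[(3Z)-4-iodopent-3-en-1-yl]oxy}dimethylsilane | C/C(I)=C/CCO[Si](C)(C)C(C)(C)C | intermediate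
12 | (2Z)-5-bromo-2-iodopent-2-ene | C/C(I)=C/CCBr | intermediate
13 | triethyl phosphonoacetate | CCOC(=O)CP(=O)(OCC)OCC | starting material
14 | ethyl (5Z)-2-(diethoxyphosphoryl)-6-iodohept-5-enoate | CCOC(=O)C(CC/C=C(/C)I)P(=O)(OCC)OCC | intermediate
15 | ethyl (2E)-7-[(4S)-4-benzyl-2-oxo-1,3-oxazolidin-3-yl]-2-[(3Z)-4-iodopent-3-en-1-yl]-7-oxohept-2-enoate | C/C(I)=C/CC/C(C(=O)OCC)=C\CCCC(=O)N1[C@@H](Cc2ccccc2)COC1=O | intermediate
16 | dibutylboron (Z)-enolate of 15 (C4=C18, OBBu2 cis to C5) | C/C(I)=C/CC/C(C(=O)OCC)=C\CC/C=C(\OB(CCCC)CCCC)N1[C@@H](Cc2ccccc2)COC1=O | intermediate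
17 | Evans syn-aldol adduct (C1 R, C2 R, C3 R, C4 S) | C/C(I)=C/CC/C(C(=O)OCC)=C\CC[C@H](C(=O)N1[C@@H](Cc2ccccc2)COC1=O)[C@H](O)[C@@H]1[C@@H](C=C)C1(C)C | intermediate
18 | C3,C18-diol (C1 R, C2 R, C3 R, C4 R) | C/C(I)=C/CC/C(C(=O)OCC)=C\CC[C@H](CO)[C@H](O)[C@@H]1[C@@H](C=C)C1(C)C | intermediate
19 | C18 TBDPS ether of 18 | C/C(I)=C/CC/C(C(=O)OCC)=C\CC[C@H](CO[Si](c1ccccc1)(c1ccccc1)C(C)(C)C)[C@H](O)[C@@H]1[C@@H](C=C)C1(C)C | intermediate
20 | B-alkyl-9-BBN borane of 19 (boron on C13, O3 as 9-BBN borinate) | C/C(I)=C/CC/C(C(=O)OCC)=C\CC[C@H](CO[Si](c1ccccc1)(c1ccccc1)C(C)(C)C)[C@H](OB1C2CCCC1CCC2)[C@@H]1[C@@H](CCB2C3CCCC2CCC3)C1(C)C | intermediate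
21 | ethyl (1R,2R,3R,4R,7E,11Z)-18-[(tert-butyldiphenylsilyl)oxy]-3-hydroxy-2,15-cyclocembra-7,11-dien-19-oate | C/C1=C/CC/C(C(=O)OCC)=C\CC[C@H](CO[Si](c2ccccc2)(c2ccccc2)C(C)(C)C)[C@H](O)[C@@H]2[C@@H](CC1)C2(C)C | intermediate
22 | ethyl (1R,2R,4R,7E,11Z)-18-[(tert-butyldiphenylsilyl)oxy]-3-oxo-2,15-cyclocembra-7,11-dien-19-oate | C/C1=C/CC/C(C(=O)OCC)=C\CC[C@H](CO[Si](c2ccccc2)(c2ccccc2)C(C)(C)C)C(=O)[C@@H]2[C@@H](CC1)C2(C)C | intermediate
23 | ethyl (1R,4R,7E,11Z)-18-[(tert-butyldiphenylsilyl)oxy]-3,15-epoxycembra-2,7,11-trien-19-oate (bridged 2,3-dihydrofuran) | C/C1=C/CC/C(C(=O)OCC)=C\CC[C@H](CO[Si](c2ccccc2)(c2ccccc2)C(C)(C)C)C2=C[C@@H](CC1)C(C)(C)O2 | intermediate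
24 | C2-protonated 23, bridgehead C3=O+ oxocarbenium trifluoroacetate | C/C1=C/CC/C(C(=O)OCC)=C\CC[C@H](CO[Si](c2ccccc2)(c2ccccc2)C(C)(C)C)C=2C[C@@H](CC1)C(C)(C)[O+]=2.[O-]C(=O)C(F)(F)F | intermediate
25 | ethyl (1R,3R,4R,7E,11Z)-18-[(tert-butyldiphenylsilyl)oxy]-3,15-epoxycembra-7,11-dien-19-oate | C/C1=C/CC/C(C(=O)OCC)=C\CC[C@H](CO[Si](c2ccccc2)(c2ccccc2)C(C)(C)C)[C@H]2C[C@@H](CC1)C(C)(C)O2 | intermediate
26 | (1R,3R,4R,7E,11Z)-18-[(tert-butyldiphenylsilyl)oxy]-3,15-epoxycembra-7,11-dien-19-ol | C/C1=C/CC/C(CO)=C\CC[C@H](CO[Si](c2ccccc2)(c2ccccc2)C(C)(C)C)[C@H]2C[C@@H](CC1)C(C)(C)O2 | intermediate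
27 | (1R,3R,4R,7E,11Z)-3,15-epoxycembra-7,11-diene-18,19-diol | C/C1=C/CC/C(CO)=C\CC[C@H](CO)[C@H]2C[C@@H](CC1)C(C)(C)O2 | intermediate
28 | (1R,3R,4R,7E,11Z)-18-hydroxy-3,15-epoxycembra-7,11-dien-19-al | C/C1=C/CC/C(C=O)=C\CC[C@H](CO)[C@H]2C[C@@H](CC1)C(C)(C)O2 | intermediate
29 | 3-{[(1R,3R,4R,7E,11Z)-3,15-epoxy-19-oxocembra-7,11-dien-18-yl]oxy}-3-oxopropanoic acid (CNP0170412.1) | C/C1=C/CC/C(C=O)=C\CC[C@H](COC(=O)CC(=O)O)[C@H]2C[C@@H](CC1)C(C)(C)O2 | target

Total step count: 20. Longest linear sequence: 14 steps (1–4, then 11–20; the branch 7–10, then 11–20, is equally long).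

**Steps most likely to fail**

**Step 16.**
- What may go wrong: the C15 cation may lose a proton before oxygen closes. Loss from a methyl group only diverts material, but loss from C1 erodes the C1 configuration. The cation may also be captured across the ring by C11=C12. The oxocarbenium ion may tautomerise to the exocyclic enol ether and scramble C4.
- Fallback, from 22 back to 25, free of cations at the ring-opening stage: heating 22 in degassed toluene (sealed, base-washed tube, about 170 °C) should trigger the neutral retro-ene (homo-[1,5]-hydrogen shift) opening of the cis-methyl/acyl cyclopropane. This gives the isopropenyl ketone F1 without touching C1 or C4.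
- Reagent-controlled CBS reduction ((S)-Me-CBS, catecholborane, −78 °C) then gives the (3R)-alcohol F2.
- Cobalt(salen)-catalysed hydrogen-atom-transfer hydroalkoxylation (silane, N-fluorocollidinium salt) is selective for the 1,1-disubstituted alkene and closes O–C15 (5-exo) to 25.

**Step 14.**
- What may go wrong: slow intramolecular transmetalation at high dilution lets protodeboronation, β-hydride elimination and intermolecular coupling to oligomers compete.
- Fallback, from 9, 5 and 14 back to 22, with the ring closed at C7=C8 instead: 9 is masked (HC(OMe)3, PPTS) as the dimethyl acetal imide F3.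
- Its dibutylboron Z-enolate F4 adds to 5 to give the syn-aldol adduct F5. LiBH4 gives the diol F6, and TBDPSCl gives the silyl ether F7.
- Hydroboration gives the B-alkyl-9-BBN borane F8. This is now coupled intermolecularly, at normal concentration, with 14 to give the phosphonate alcohol F9.
- Dess–Martin oxidation gives the phosphonate ketone F10, and PPTS in wet acetone frees the keto aldehyde F11.
- An intramolecular HWE reaction (LiCl, DBU, MeCN, high dilution) gives 22.

**Step 20.**
- What may go wrong: Knoevenagel condensation of Meldrum's acid with the enal may compete, and the half ester may decarboxylate at the reaction temperature.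
- Fallback, from 28 back to 29: carbodiimide esterification (EDC·HCl, DMAP, CH2Cl2, 0 °C) with allyl hydrogen malonate gives the allyl malonate F12. Its allyl group is then removed at room temperature with Pd(PPh3)4 and sodium 4-methylbenzenesulfinate, followed by mild acidification, to give 29.

**Further compounds**
F1 | step 16 | ethyl (1R,4R,7E,11Z)-18-[(tert-butyldiphenylsilyl)oxy]-3-oxocembra-7,11,15-trien-19-oate (isopropenyl ketone) | C/C1=C/CC/C(C(=O)OCC)=C\CC[C@H](CO[Si](c2ccccc2)(c2ccccc2)C(C)(C)C)C(=O)C[C@@H](CC1)C(C)=C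
F2 | step 16 | ethyl (1R,3R,4R,7E,11Z)-18-[(tert-butyldiphenylsilyl)oxy]-3-hydroxycembra-7,11,15-trien-19-oate | C/C1=C/CC/C(C(=O)OCC)=C\CC[C@H](CO[Si](c2ccccc2)(c2ccccc2)C(C)(C)C)[C@H](O)C[C@@H](CC1)C(C)=C
F3 | step 14 | (4S)-4-benzyl-3-(5,5-dimethoxypentanoyl)-1,3-oxazolidin-2-one | COC(CCCC(=O)N1[C@@H](Cc2ccccc2)COC1=O)OC
F4 | step 14 | dibutylboron (Z)-enolate of F3 | COC(OC)CC/C=C(\OB(CCCC)CCCC)N1[C@@H](Cc2ccccc2)COC1=O
F5 | step 14 | syn-aldol adduct of F3 and 5 | COC(OC)CC[C@H](C(=O)N1[C@@H](Cc2ccccc2)COC1=O)[C@H](O)[C@@H]1[C@@H](C=C)C1(C)C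
F6 | step 14 | C3,C18-diol with C7 dimethyl acetal | COC(OC)CC[C@H](CO)[C@H](O)[C@@H]1[C@@H](C=C)C1(C)C
F7 | step 14 | C18 TBDPS ether of F6 | COC(OC)CC[C@H](CO[Si](c1ccccc1)(c1ccccc1)C(C)(C)C)[C@H](O)[C@@H]1[C@@H](C=C)C1(C)C
F8 | step 14 | B-alkyl-9-BBN borane of F7 (O3 as 9-BBN borinate) | COC(OC)CC[C@H](CO[Si](c1ccccc1)(c1ccccc1)C(C)(C)C)[C@H](OB1C2CCCC1CCC2)[C@@H]1[C@@H](CCB2C3CCCC2CCC3)C1(C)C
F9 | step 14 | open-chain (11Z)-phosphonate alcohol | COC(OC)CC[C@H](CO[Si](c1ccccc1)(c1ccccc1)C(C)(C)C)[C@H](O)[C@@H]1[C@@H](CC/C(C)=C\CCC(C(=O)OCC)P(=O)(OCC)OCC)C1(C)C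
F10 | step 14 | open-chain (11Z)-phosphonate C3 ketone | COC(OC)CC[C@H](CO[Si](c1ccccc1)(c1ccccc1)C(C)(C)C)C(=O)[C@@H]1[C@@H](CC/C(C)=C\CCC(C(=O)OCC)P(=O)(OCC)OCC)C1(C)C
F11 | step 14 | open-chain C3-keto C7-aldehyde phosphonate | O=CCC[C@H](CO[Si](c1ccccc1)(c1ccccc1)C(C)(C)C)C(=O)[C@@H]1[C@@H](CC/C(C)=C\CCC(C(=O)OCC)P(=O)(OCC)OCC)C1(C)C
F12 | step 20 | allyl (1R,3R,4R,7E,11Z)-3,15-epoxy-19-oxocembra-7,11-dien-18-yl malonate | C/C1=C/CC/C(C=O)=C\CC[C@H](COC(=O)CC(=O)OCC=C)[C@H]2C[C@@H](CC1)C(C)(C)O2
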